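**Retrosynthetic overview**
1. Target 17 ⇒ pyranone 11 + formaldehyde + 2-methylpropene: the dihydropyran ring (hetero-Diels–Alder) and ring A (pyranone-to-arene Claisen closure) are both made in the last flask.
2. 11 ⇒ triacetic acid lactone 9 (supplies all six ring A carbons) + ester 8, joined at the lactone 6-methyl group.
3. 8 ⇒ aldehyde 5 (Wittig, conjugate reduction) ⇒ 3-bromo-4,5-dihydroxybenzaldehyde 1 (4-O-methylation, Stille prenylation).
4. Ring order: ring B is bought; then the pyran ring, then ring A, in one operation; the pyranone ring is consumed.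

Assumption: the target has no stereocentre and no E/Z-isomeric double bond, so it is achiral and no asymmetric step is needed.

**Route**

Step 1
Reactants: 1 3-bromo-4,5-dihydroxybenzaldehyde; 2 iodomethane
Product: 3 3-bromo-5-hydroxy-4-methoxybenzaldehyde
Conditions: MeI (1.1 equiv), Li2CO3 (1.2 equiv), DMF, 45 °C
Reagents that add atoms: iodomethane (2), CI
Why: Williamson etherification is selective for the 4-OH, the most acidic phenol (para to the formyl group, ortho to Br), which the weak base Li2CO3 deprotonates preferentially.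

Step 2
Reactants: 3 3-bromo-5-hydroxy-4-methoxybenzaldehyde; 4 tributyl(3-methylbut-2-en-1-yl)stannane
Product: 5 3-hydroxy-4-methoxy-5-(3-methylbut-2-en-1-yl)benzaldehyde
Conditions: Pd(PPh3)4 (5 mol%), DMF, 100 °C
Reagents that add atoms: tributyl(3-methylbut-2-en-1-yl)stannane (4), CCCC[Sn](CCCC)(CCCC)CC=C(C)C
Why: Stille cross-coupling (oxidative addition of the aryl bromide to zerovalent palladium, transmetalation, reductive elimination at the unsubstituted allyl terminus) gives the linear prenyl arene and tolerates the aldehyde and the free phenol.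

Step 3
Reactants: 5 3-hydroxy-4-methoxy-5-(3-methylbut-2-en-1-yl)benzaldehyde; 6 methyl (triphenylphosphoranylidene)acetate
Product: 7 methyl (2E)-3-[3-hydroxy-4-methoxy-5-(3-methylbut-2-en-1-yl)phenyl]prop-2-enoate
Conditions: Ph3P=CHCO2Me (1.2 equiv), toluene, 90 °C
Reagents that add atoms: methyl (triphenylphosphoranylidene)acetate (6), COC(=O)C=P(c1ccccc1)(c1ccccc1)c1ccccc1
Why: Wittig olefination with a stabilized ylide gives the (E)-cinnamate and leaves the phenol and the prenyl alkene untouched.

Step 4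
Reactants: 7 methyl (2E)-3-[3-hydroxy-4-methoxy-5-(3-methylbut-2-en-1-yl)phenyl]prop-2-enoate
Product: 8 methyl 3-[3-hydroxy-4-methoxy-5-(3-methylbut-2-en-1-yl)phenyl]propanoate
Conditions: Mg turnings (4 equiv), MeOH, 0 °C → rt
Reagents that add atoms: none
Why: Dissolving-metal conjugate reduction (Mg/MeOH, single-electron transfer) reduces only the ester-conjugated C=C; the isolated trisubstituted prenyl alkene is not reduced.

Step 5
Reactants: 9 4-hydroxy-6-methyl-2H-pyran-2-one (triacetic acid lactone); 8 methyl 3-[3-hydroxy-4-methoxy-5-(3-methylbut-2-en-1-yl)phenyl]propanoate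
Product: 11 4-hydroxy-6-{4-[3-hydroxy-4-methoxy-5-(3-methylbut-2-en-1-yl)phenyl]-2-oxobutyl}-2H-pyran-2-one, via pyranone dianion 10 (not isolated)
Conditions: 9 (3.3 equiv), LiN(iPr)2 (6.6 equiv), THF–DMPU, −78 → 0 °C; then 8, −78 °C → rt; 1 M HCl
Reagents that add atoms: none
Why: Crossed Claisen condensation: the dianion reacts only through its 6-methyl carbanion (the 4-oxido group shields C3 and C5), one extra equivalent absorbs the phenol proton of 8, and the β-keto pyranone product is protected as its enolate.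

Step 6
Reactants: 11 4-hydroxy-6-{4-[3-hydroxy-4-methoxy-5-(3-methylbut-2-en-1-yl)phenyl]-2-oxobutyl}-2H-pyran-2-one; 12 formaldehyde (charged as paraformaldehyde); 13 2-methylpropene
Product: 17 1-(5,7-dihydroxy-2,2-dimethyl-3,4-dihydro-2H-chromen-6-yl)-3-[3-hydroxy-4-methoxy-5-(3-methylbut-2-en-1-yl)phenyl]propan-1-one, via 3-methylenepyran-2,4-dione 14 (not isolated), via pyranopyranone 15 (not isolated), via ring-opened keto ester 16 (not isolated)
Conditions: (CH2O)n (1.1 equiv), 2-methylpropene (20 equiv), ethylenediammonium diacetate (10 mol%), 1,4-dioxane, sealed tube, 90 °C; vent; then Mg(OMe)2 (6 equiv), MeOH, reflux; 1 M HCl, 0 °C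
Reagents that add atoms: formaldehyde (12), C=O; 2-methylpropene (13), C=C(C)C
Why: Proposed new method: Knoevenagel condensation of formaldehyde at C3 of the 4-hydroxypyranone gives oxadiene 14, whose inverse-demand hetero-Diels–Alder reaction with 2-methylpropene (oxygen to the more substituted carbon) closes the 2,2-dimethyldihydropyran on the only pyranone OH; Mg(OMe)2 then opens the lactone to 16, and the chelated β-diketone carbon attacks the ester (Claisen/Dieckmann-type closure, the biomimetic tetraketide-to-acylphloroglucinol cyclization), so ring A aromatizes with the acyl group between two OH groups and the pyran oxygen para to it; the closest known reactions are the three-component Knoevenagel/hetero-Diels–Alder reaction of 4-hydroxycoumarins and 4-hydroxy-2-pyranones with alkenes and the Mg(OMe)2-induced rearrangement of 6-(2-oxoalkyl)-4-hydroxy-2-pyranones to acylphloroglucinols; no stereocentre is formed.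

**Compound list**
1 | 3-bromo-4,5-dihydroxybenzaldehyde | O=Cc1cc(O)c(O)c(Br)c1 | starting material
2 | iodomethane | CI | starting material
3 | 3-bromo-5-hydroxy-4-methoxybenzaldehyde | COc1c(O)cc(C=O)cc1Br | intermediate
4 | tributyl(3-methylbut-2-en-1-yl)stannane | CCCC[Sn](CCCC)(CCCC)CC=C(C)C | starting material
5 | 3-hydroxy-4-methoxy-5-(3-methylbut-2-en-1-yl)benzaldehyde | COc1c(O)cc(C=O)cc1CC=C(C)C | intermediate
6 | methyl (triphenylphosphoranylidene)acetate | COC(=O)C=P(c1ccccc1)(c1ccccc1)c1ccccc1 | starting material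
7 | methyl (2E)-3-[3-hydroxy-4-methoxy-5-(3-methylbut-2-en-1-yl)phenyl]prop-2-enoate | COC(=O)/C=C/c1cc(O)c(OC)c(CC=C(C)C)c1 | intermediate
8 | methyl 3-[3-hydroxy-4-methoxy-5-(3-methylbut-2-en-1-yl)phenyl]propanoate | COC(=O)CCc1cc(O)c(OC)c(CC=C(C)C)c1 | intermediate
9 | 4-hydroxy-6-methyl-2H-pyran-2-one (triacetic acid lactone) | CC1=CC(O)=CC(=O)O1 | starting material
10 | dilithium dianion of 9 (4-oxido, 6-CH2 carbanion) | [Li+].[Li+].[CH2-]C1=CC([O-])=CC(=O)O1 | intermediate (not isolated)
11 | 4-hydroxy-6-{4-[3-hydroxy-4-methoxy-5-(3-methylbut-2-en-1-yl)phenyl]-2-oxobutyl}-2H-pyran-2-one | COc1c(O)cc(CCC(=O)CC2=CC(O)=CC(=O)O2)cc1CC=C(C)C | intermediate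
12 | formaldehyde (charged as paraformaldehyde) | C=O | starting material
13 | 2-methylpropene | C=C(C)C | starting material
14 | 6-{4-[3-hydroxy-4-methoxy-5-(3-methylbut-2-en-1-yl)phenyl]-2-oxobutyl}-3-methylidene-2H-pyran-2,4(3H)-dione | C=C1C(=O)C=C(CC(=O)CCc2cc(O)c(OC)c(CC=C(C)C)c2)OC1=O | intermediate (not isolated)
15 | 7-{4-[3-hydroxy-4-methoxy-5-(3-methylbut-2-en-1-yl)phenyl]-2-oxobutyl}-2,2-dimethyl-3,4-dihydro-2H,5H-pyrano[4,3-b]pyran-5-one | O=C1OC(CC(=O)CCc2cc(O)c(OC)c(CC=C(C)C)c2)=CC2=C1CCC(C)(C)O2 | intermediate (not isolated)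
16 | methyl 2-{6-[3-hydroxy-4-methoxy-5-(3-methylbut-2-en-1-yl)phenyl]-2,4-dioxohexyl}-6,6-dimethyl-5,6-dihydro-4H-pyran-3-carboxylate | COC(=O)C1=C(CC(=O)CC(=O)CCc2cc(O)c(OC)c(CC=C(C)C)c2)OC(C)(C)CC1 | intermediate (not isolated)
17 | 1-(5,7-dihydroxy-2,2-dimethyl-3,4-dihydro-2H-chromen-6-yl)-3-[3-hydroxy-4-methoxy-5-(3-methylbut-2-en-1-yl)phenyl]propan-1-one | COc1c(O)cc(CCC(=O)c2c(O)cc3c(c2O)CCC(C)(C)O3)cc1CC=C(C)C | target

**Totals**
Total step count: 6. Longest linear sequence: 6 steps (1 → 3 → 5 → 7 → 8 → 11 → 17).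

**Steps most likely to fail, with fallbacks**

Step 6 is the most likely to fail. Formaldehyde may condense at the side-chain methylene of 11, the oxadiene 14 may be trapped by a second pyranone instead of 2-methylpropene, or methoxide may not lead to ring A. The fallback takes ring A from an arene and builds the ketone chain by aldol chemistry; it sets out from aldehyde 5 and rejoins the route at 17. Commercial 2,4,6-trihydroxyacetophenone is O-alkylated at its 4-OH with 3-chloro-3-methylbut-1-yne (K2CO3, KI, acetone, reflux) to 1-[2,6-dihydroxy-4-(2-methylbut-3-yn-2-yloxy)phenyl]ethanone F1. Heating (N,N-diethylaniline, 190 °C; propargyl Claisen rearrangement then oxa-6π closure, unambiguous because both ortho positions are equivalent) gives 1-(5,7-dihydroxy-2,2-dimethyl-2H-chromen-6-yl)ethanone F2. Hydrogenation (H2, Pd/C, EtOAc) gives 1-(5,7-dihydroxy-2,2-dimethyl-3,4-dihydro-2H-chromen-6-yl)ethanone F3. Claisen–Schmidt condensation with 5 (KOH, EtOH, rt) gives (2E)-1-(5,7-dihydroxy-2,2-dimethyl-3,4-dihydro-2H-chromen-6-yl)-3-[3-hydroxy-4-methoxy-5-(3-methylbut-2-en-1-yl)phenyl]prop-2-en-1-one F4. Hydrogenation of the enone only (H2, RhCl(PPh3)3, benzene–EtOH; the trisubstituted prenyl alkene is inert) gives 17.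

Step 5 is the second risk. The dianion 10 is poorly soluble and may deprotonate ester 8 at its α-carbon instead of acylating. The fallback reverses the order of events, so the nucleophile is a neutral, soluble pyranone without an acidic OH; it sets out from 9 and rejoins the route at 15. Knoevenagel/hetero-Diels–Alder reaction of 9 with 12 and 13 (ethylenediammonium diacetate, 1,4-dioxane, sealed tube, 90 °C) gives 2,2,7-trimethyl-3,4-dihydro-2H,5H-pyrano[4,3-b]pyran-5-one F5. Deprotonation of its 7-methyl group (LiN(iPr)2, THF, −78 °C) and acylation with 8 (2 equiv of the lithiated pyranone) gives 15, now isolated. Only the Mg(OMe)2 stage of step 6 is then run on 15 to reach 17.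

Step 2 is the third risk. The prenylstannane may couple partly through its substituted terminus (1,1-dimethylallyl isomer) or react sluggishly with this electron-rich bromide. The fallback separates C–C coupling from the build-up of the trisubstituted alkene; it sets out from 3 and rejoins the route at 5. Stille coupling of 3 with allyltributylstannane (Pd(PPh3)4, DMF, 90 °C), which has no regiochemical ambiguity, gives 3-hydroxy-4-methoxy-5-(prop-2-en-1-yl)benzaldehyde F6. Olefin cross-metathesis with 2-methylbut-2-ene (second-generation Grubbs catalyst, CH2Cl2, 40 °C) gives 5.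

**Further compounds**
F1 | step 6 | 1-[2,6-dihydroxy-4-(2-methylbut-3-yn-2-yloxy)phenyl]ethanone | CC(=O)c1c(O)cc(OC(C)(C)C#C)cc1O
F2 | step 6 | 1-(5,7-dihydroxy-2,2-dimethyl-2H-chromen-6-yl)ethanone | CC(=O)c1c(O)cc2OC(C)(C)C=Cc2c1O
F3 | step 6 | 1-(5,7-dihydroxy-2,2-dimethyl-3,4-dihydro-2H-chromen-6-yl)ethanone | CC(=O)c1c(O)cc2OC(C)(C)CCc2c1O
F4 | step 6 | (2E)-1-(5,7-dihydroxy-2,2-dimethyl-3,4-dihydro-2H-chromen-6-yl)-3-[3-hydroxy-4-methoxy-5-(3-methylbut-2-en-1-yl)phenyl]prop-2-en-1-one | COc1c(O)cc(/C=C/C(=O)c2c(O)cc3OC(C)(C)CCc3c2O)cc1CC=C(C)C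
F5 | step 5 | 2,2,7-trimethyl-3,4-dihydro-2H,5H-pyrano[4,3-b]pyran-5-one | CC1=CC2=C(CCC(C)(C)O2)C(=O)O1
F6 | step 2 | 3-hydroxy-4-methoxy-5-(prop-2-en-1-yl)benzaldehyde | COc1c(O)cc(C=O)cc1CC=C
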